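**Plan**

- Feature: numbered as a benzofuran (O1, C2, C3, C3a, C4 to C7, C7a), the carbocycle of the target is a para-quinone methide (C6=O, C4=C5, C7=C7a, exocyclic C3a=C3). Its lactone oxygen O1 sits on C7a, the carbon β to the C6 carbonyl, so a carboxyl carried on C3 can close the five-membered lactone ring by conjugate addition once a C6 phenol has been oxidised.
- Cuts, in retrosynthetic order: the phenolic O–Si bond; the O1–C7a lactone bond (with removal of four hydrogens) back to a diarylacetic acid; the C3–C3a bond (ester enolate arylation); the two phenyl–arene bonds at C4 and C7 (Suzuki coupling).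
- Forward: the central terphenyl ring is assembled first, desymmetrised by mono-demethylation, brominated para to the new phenol and protected. The silyloxyphenylacetate is then joined at C3a, hydrogenolysis frees phenol and acid, the lactone ring (the only ring made) closes in the oxidation, and the silyl group is removed last.
- Stereochemistry: the target has no stereocentre. C3 is racemic in the intermediates and becomes trigonal in the key step; the C3=C3a geometry is fixed by the lactone ring.

Key step: step 9

Remark: 1,4-dibromo-2,3-dimethoxybenzene is assumed to be purchasable, and the target is handled as the C6-oxo tautomer drawn in its SMILES. TBS stands for tert-butyldimethylsilyl.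

**Route**

Step 1
Reactants: 1 1,4-dibromo-2,3-dimethoxybenzene; 2 phenylboronic acid
Product: 3 2,3-dimethoxy-1,4-diphenylbenzene
Conditions: 2 (2.5 equiv), Pd(OAc)2 (cat.), SPhos (cat.), K3PO4, PhMe/H2O, 100 °C
Reagents that add atoms: none
Why: Twofold Suzuki–Miyaura coupling; the electron-rich biarylphosphine catalyst should couple both methoxy-flanked C–Br bonds cleanly.

Step 2
Reactants: 3 2,3-dimethoxy-1,4-diphenylbenzene
Product: 4 2-methoxy-3,6-diphenylphenol
Conditions: NaSEt (2 equiv), DMF, 130 °C; then aq. HCl
Reagents that add atoms: none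
Why: Thiolate SN2 O-demethylation of an aryl methyl ether; 3 is symmetric, so either methyl gives the same phenol, and the phenoxide formed protects the neighbouring ether because a catecholate dianion would have to leave.

Step 3
Reactants: 4 2-methoxy-3,6-diphenylphenol
Product: 5 4-bromo-2-methoxy-3,6-diphenylphenol
Conditions: NBS (1.0 equiv), MeCN, 0 °C → rt
Reagents that add atoms: N-bromosuccinimide, O=C1CCC(=O)N1Br
Why: Electrophilic aromatic bromination directed by the free hydroxyl; both ortho positions are blocked, so bromine should enter para to OH (as in the 4-bromination of guaiacol) and not para to the twisted, weaker-donating methoxy group.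

Step 4
Reactants: 5 4-bromo-2-methoxy-3,6-diphenylphenol
Product: 6 1-benzyloxy-4-bromo-2-methoxy-3,6-diphenylbenzene
Conditions: BnBr, K2CO3, DMF, 60 °C
Reagents that add atoms: benzyl bromide, BrCc1ccccc1
Why: Williamson ether synthesis; the benzyl ether shields the phenol from the strong base of the enolate coupling and later leaves in the same operation as the benzyl ester.

Step 5
Reactants: 7 4-hydroxyphenylacetic acid
Product: 8 benzyl 2-(4-hydroxyphenyl)acetate
Conditions: BnBr (1.05 equiv), KHCO3, DMF, rt → 40 °C
Reagents that add atoms: benzyl bromide, BrCc1ccccc1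
Why: Chemoselective carboxylate O-alkylation (SN2); hydrogen carbonate deprotonates the acid but not the phenol, so only the carboxylate is benzylated.

Step 6
Reactants: 8 benzyl 2-(4-hydroxyphenyl)acetate
Product: 9 benzyl 2-[4-(tert-butyldimethylsilyloxy)phenyl]acetate
Conditions: TBSCl, imidazole, DMF, rt
Reagents that add atoms: tert-butyldimethylsilyl chloride, CC(C)(C)[Si](C)(C)Cl
Why: Standard imidazole-mediated silylation of an unhindered phenol; the silyl ether is the group that keeps the pendant ring out of the later oxidation.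

Step 7
Reactants: 6 1-benzyloxy-4-bromo-2-methoxy-3,6-diphenylbenzene; 9 benzyl 2-[4-(tert-butyldimethylsilyloxy)phenyl]acetate
Product: 10 benzyl 2-(4-benzyloxy-3-methoxy-2,5-diphenylphenyl)-2-[4-(tert-butyldimethylsilyloxy)phenyl]acetate (racemic)
Conditions: LiN(SiMe3)2 (2.3 equiv), Pd(dba)2 (cat.), P(t-Bu)3 (cat.), PhMe, rt → 50 °C; then aq. NH4Cl
Reagents that add atoms: none
Why: Palladium-catalysed α-arylation of an ester enolate forms the C3–C3a bond; the bulky electron-rich phosphine should cope with the ortho-phenyl bromide, the more acidic product is held as its enolate and is too hindered for a second arylation, and the new stereocentre is formed racemic and is lost later.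

Step 8
Reactants: 10 benzyl 2-(4-benzyloxy-3-methoxy-2,5-diphenylphenyl)-2-[4-(tert-butyldimethylsilyloxy)phenyl]acetate (racemic)
Product: 11 2-[4-(tert-butyldimethylsilyloxy)phenyl]-2-(4-hydroxy-3-methoxy-2,5-diphenylphenyl)acetic acid (racemic)
Conditions: H2 (1 atm), Pd/C, EtOAc, rt
Reagents that add atoms: none
Why: Catalytic hydrogenolysis removes the benzyl ether and the benzyl ester in one operation, and the aryl silyl ether should be inert in the aprotic solvent.

Step 9
Reactants: 11 2-[4-(tert-butyldimethylsilyloxy)phenyl]-2-(4-hydroxy-3-methoxy-2,5-diphenylphenyl)acetic acid (racemic)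
Product: 15 3-[4-(tert-butyldimethylsilyloxy)phenyl]-5-methoxy-4,7-diphenylbenzofuran-2,6-dione, via quinone methide acid 12 (not isolated), via dienol lactone 13 (not isolated), via 6-hydroxy lactone 14 (not isolated)
Conditions: DDQ (2.2 equiv, two portions), 4 Å MS, 1,4-dioxane, rt → 60 °C
Reagents that add atoms: none
Why: Proposed new method: DDQ should take hydride from the doubly benzylic C3–H para to the only free phenol (C6–OH) of 11 and give the para-quinone methide acid 12 (C6=O, C4=C5, C7=C7a, C3a=C3), whose E and Z forms can interconvert through the O-protonated benzylic cation in the acidic, base-free medium. In the E form the carboxyl oxygen lies next to C7a, the unsubstituted carbon β to the C6 carbonyl, and the crowded, twisted C3=C3a bond lets it reach the π-face there, so a 5-exo-trig oxa-Michael addition closes the lactone ring (O1–C7a) to dienol 13. Loss of the C7a proton with reprotonation at C3 re-aromatises 13 to the 6-hydroxy-3H-benzofuran-2-one 14, and the second equivalent of DDQ dehydrogenates its C3–H/C6–OH pair to 15. The closest known reaction types are the DDQ oxidation of 4-hydroxydiarylmethanes to quinone methides, the lactonisation of cis,cis-muconic acid (a carboxyl adding 5-exo to the β-carbon of the distal unsaturated acid) and the oxidative lactonisation of phenolic acids with PhI(OAc)2. No stereocentre survives: C3 of 11 and 14 and C7a of 13 are racemic and end trigonal. The step needs chemoselectivity for the central ring and regioselectivity for C7a: the pendant phenol is silylated and cannot form a quinone methide, closure at C3 would mean a three-membered lactone, closure at C4 gives an adduct that cannot aromatise and reverts, and dry base-free dioxane keeps the acid un-ionised to hold back oxidative decarboxylation and hydration at C3.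

Step 10
Reactants: 15 3-[4-(tert-butyldimethylsilyloxy)phenyl]-5-methoxy-4,7-diphenylbenzofuran-2,6-dione
Product: 16 3-(4-hydroxyphenyl)-5-methoxy-4,7-diphenylbenzofuran-2,6-dione
Conditions: HF·pyridine, THF/pyridine, 0 °C → rt
Reagents that add atoms: none
Why: Fluoride-driven cleavage of the aryl silyl ether under mildly acidic conditions, which should spare the lactone and the quinone methide that basic fluoride or hydroxide could open.

**Compound list**

1 | 1,4-dibromo-2,3-dimethoxybenzene | COc1c(Br)ccc(Br)c1OC | starting material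
2 | phenylboronic acid | OB(O)c1ccccc1 | starting material
3 | 2,3-dimethoxy-1,4-diphenylbenzene | COc1c(-c2ccccc2)ccc(-c2ccccc2)c1OC | intermediate
4 | 2-methoxy-3,6-diphenylphenol | COc1c(O)c(-c2ccccc2)ccc1-c1ccccc1 | intermediate
5 | 4-bromo-2-methoxy-3,6-diphenylphenol | COc1c(O)c(-c2ccccc2)cc(Br)c1-c1ccccc1 | intermediate
6 | 1-benzyloxy-4-bromo-2-methoxy-3,6-diphenylbenzene | COc1c(OCc2ccccc2)c(-c2ccccc2)cc(Br)c1-c1ccccc1 | intermediate
7 | 4-hydroxyphenylacetic acid | O=C(O)Cc1ccc(O)cc1 | starting material
8 | benzyl 2-(4-hydroxyphenyl)acetate | O=C(Cc1ccc(O)cc1)OCc1ccccc1 | intermediate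
9 | benzyl 2-[4-(tert-butyldimethylsilyloxy)phenyl]acetate | O=C(Cc1ccc(O[Si](C)(C)C(C)(C)C)cc1)OCc1ccccc1 | intermediate
10 | benzyl 2-(4-benzyloxy-3-methoxy-2,5-diphenylphenyl)-2-[4-(tert-butyldimethylsilyloxy)phenyl]acetate (racemic) | O=C(OCc1ccccc1)C(c1ccc(O[Si](C)(C)C(C)(C)C)cc1)c1cc(-c2ccccc2)c(OCc2ccccc2)c(OC)c1-c1ccccc1 | intermediate
11 | 2-[4-(tert-butyldimethylsilyloxy)phenyl]-2-(4-hydroxy-3-methoxy-2,5-diphenylphenyl)acetic acid (racemic) | OC(=O)C(c1ccc(O[Si](C)(C)C(C)(C)C)cc1)c1cc(-c2ccccc2)c(O)c(OC)c1-c1ccccc1 | intermediate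
12 | (E)-2-[4-(tert-butyldimethylsilyloxy)phenyl]-2-(3-methoxy-4-oxo-2,5-diphenylcyclohexa-2,5-dien-1-ylidene)acetic acid (carboxyl on the side of the ring CH) | OC(=O)/C(c1ccc(O[Si](C)(C)C(C)(C)C)cc1)=C1\C=C(c2ccccc2)C(=O)C(OC)=C1c1ccccc1 | intermediate
13 | 3-[4-(tert-butyldimethylsilyloxy)phenyl]-6-hydroxy-5-methoxy-4,7-diphenyl-7aH-benzofuran-2-one (racemic at C7a; double bonds C3=C3a, C4=C5, C6=C7) | COC1=C(c2ccccc2)C2=C(c3ccc(O[Si](C)(C)C(C)(C)C)cc3)C(=O)OC2C(c2ccccc2)=C1O | intermediate
14 | 3-[4-(tert-butyldimethylsilyloxy)phenyl]-6-hydroxy-5-methoxy-4,7-diphenyl-3H-benzofuran-2-one (racemic) | COc1c(O)c(-c2ccccc2)c2OC(=O)C(c3ccc(O[Si](C)(C)C(C)(C)C)cc3)c2c1-c1ccccc1 | intermediate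
15 | 3-[4-(tert-butyldimethylsilyloxy)phenyl]-5-methoxy-4,7-diphenylbenzofuran-2,6-dione | COC1=C(c2ccccc2)C2=C(c3ccc(O[Si](C)(C)C(C)(C)C)cc3)C(=O)OC2=C(c2ccccc2)C1=O | intermediate
16 | 3-(4-hydroxyphenyl)-5-methoxy-4,7-diphenylbenzofuran-2,6-dione | COC1=C(c2ccccc2)C2=C(c3ccc(O)cc3)C(=O)OC2=C(c2ccccc2)C1=O | target

**Count**

Total steps: 10. Longest linear sequence: 8 steps (steps 1, 2, 3, 4, 7, 8, 9, 10, from 1); the side branch (steps 5 and 6) joins at step 7.

**Steps most likely to fail**

1. Step 9 (key step). The phenolic acid may undergo oxidative decarboxylation faster than hydride loss from C3, or the quinone methide may be captured at C3 by outside nucleophiles before the carboxyl closes on C7a. The fallback uses known chemistry, sets out from phenol 4 (with ester 9 as the second component) and returns at 15; it brings the C7a oxygen in on a quinone and closes the ring by forming C3–C3a instead. Oxidation of 4 with (KO3S)2NO (Fremy's salt) in buffered aqueous acetone should give 2-methoxy-3,6-diphenyl-1,4-benzoquinone F1. Thiele–Winter acetoxylation (Ac2O, BF3·OEt2) at its only free ring carbon should give 5-methoxy-3,6-diphenylbenzene-1,2,4-triyl triacetate F2. Hydrolysis (NaOH, MeOH, air; then HCl) with autoxidation should give 2-hydroxy-5-methoxy-3,6-diphenyl-1,4-benzoquinone F3. Hydrogenolysis of 9 (H2, Pd/C, EtOAc) should give 2-[4-(tert-butyldimethylsilyloxy)phenyl]acetic acid F4. Esterification of the hydroxyl of F3 with F4 (DCC, DMAP, CH2Cl2) should give 4-methoxy-3,6-dioxo-2,5-diphenylcyclohexa-1,4-dien-1-yl 2-[4-(tert-butyldimethylsilyloxy)phenyl]acetate F5. Its activated methylene should then condense with the neighbouring quinone carbonyl (Et3N, intramolecular Knoevenagel condensation, loss of water) to give 15.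

2. Step 7. Oxidative addition and transmetalation may be slow at the ortho-phenyl-flanked C–Br bond, so that hydrodebromination or Claisen self-condensation of the benzyl ester enolate takes over. The fallback sets out from bromide 6, returns at 10 and reverses the order in which the two aryl groups are attached to C3. Benzyl bromoacetate and Zn should give bromo(2-benzyloxy-2-oxoethyl)zinc F6, a small and neutral Reformatsky enolate. Its coupling with 6 (Pd(dba)2, P(t-Bu)3, THF) should give benzyl 2-(4-benzyloxy-3-methoxy-2,5-diphenylphenyl)acetate F7. α-Arylation of F7 with the unhindered, purchasable tert-butyl(4-bromophenoxy)dimethylsilane (Pd(dba)2, P(t-Bu)3, LiN(SiMe3)2, PhMe) should then give 10.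

3. Step 3. Site selectivity may be lost (attack para to the methoxy group), or over-bromination or oxidation of the electron-rich phenol may occur. The fallback sets out from phenol 4, returns at acid 11 and needs no aryl halide, so steps 4, 7 and 8 fall away. Acid-catalysed Friedel–Crafts alkylation of 4 with purchasable 4-hydroxymandelic acid (cat. TfOH, hexafluoroisopropanol, rt) uses a stabilised 4-hydroxybenzylic cation, a far more discriminating electrophile than a bromine source. It should attack para to the hydroxyl and give 2-(4-hydroxyphenyl)-2-(4-hydroxy-3-methoxy-2,5-diphenylphenyl)acetic acid F8. TBSCl and imidazole (DMF, 0 °C) should silylate the carboxyl and the unhindered pendant phenol but not the central hydroxyl flanked by methoxy and phenyl, giving tert-butyldimethylsilyl 2-[4-(tert-butyldimethylsilyloxy)phenyl]-2-(4-hydroxy-3-methoxy-2,5-diphenylphenyl)acetate F9. Hydrolysis of the silyl ester on work-up (AcOH, THF/H2O) should give 11.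

**Further compounds**

F1 | step 9 | 2-methoxy-3,6-diphenyl-1,4-benzoquinone | COC1=C(c2ccccc2)C(=O)C=C(c2ccccc2)C1=O
F2 | step 9 | 5-methoxy-3,6-diphenylbenzene-1,2,4-triyl triacetate | COc1c(OC(C)=O)c(-c2ccccc2)c(OC(C)=O)c(OC(C)=O)c1-c1ccccc1
F3 | step 9 | 2-hydroxy-5-methoxy-3,6-diphenyl-1,4-benzoquinone | COC1=C(c2ccccc2)C(=O)C(O)=C(c2ccccc2)C1=O
F4 | step 9 | 2-[4-(tert-butyldimethylsilyloxy)phenyl]acetic acid | OC(=O)Cc1ccc(O[Si](C)(C)C(C)(C)C)cc1
F5 | step 9 | 4-methoxy-3,6-dioxo-2,5-diphenylcyclohexa-1,4-dien-1-yl 2-[4-(tert-butyldimethylsilyloxy)phenyl]acetate | COC1=C(c2ccccc2)C(=O)C(OC(=O)Cc2ccc(O[Si](C)(C)C(C)(C)C)cc2)=C(c2ccccc2)C1=O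
F6 | step 7 | bromo(2-benzyloxy-2-oxoethyl)zinc | Br[Zn]CC(=O)OCc1ccccc1
F7 | step 7 | benzyl 2-(4-benzyloxy-3-methoxy-2,5-diphenylphenyl)acetate | O=C(Cc1cc(-c2ccccc2)c(OCc2ccccc2)c(OC)c1-c1ccccc1)OCc1ccccc1
F8 | step 3 | 2-(4-hydroxyphenyl)-2-(4-hydroxy-3-methoxy-2,5-diphenylphenyl)acetic acid (racemic) | OC(=O)C(c1ccc(O)cc1)c1cc(-c2ccccc2)c(O)c(OC)c1-c1ccccc1
F9 | step 3 | tert-butyldimethylsilyl 2-[4-(tert-butyldimethylsilyloxy)phenyl]-2-(4-hydroxy-3-methoxy-2,5-diphenylphenyl)acetate (racemic) | CC(C)(C)[Si](C)(C)OC(=O)C(c1ccc(O[Si](C)(C)C(C)(C)C)cc1)c1cc(-c2ccccc2)c(O)c(OC)c1-c1ccccc1
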